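## Retrosynthetic overview

(Locants are those of the 2H-chromene skeleton of the target, O-1 to C-8a; ring A is the carbocycle, ring B the pyran.)

1. The C-7 acyl group is disconnected last (enol ester, then 1,3-acyl shift), because its α-CH2 would otherwise compete in the ring closure; this leaves a bicyclic chromene-dione.
2. The chromene-dione is opened to an acyclic 3,5,7-trione: one operation makes C-8a=C-4a (closing ring A) and then C-2–C-3 (closing ring B).
3. Enabling feature: C-8a carries O-1 and lies α to the C-8 carbonyl, with C-4a as the β-carbon, so C-8a=C-4a is the enone bond of an aldol condensation of an α-alkoxy ketone. The same O-1 carries C-2 at the ketone level, so O-1–C-2(Me2) can be a ketal (latent oxocarbenium) that the C-4=C-3 vinylsilane on C-4a reaches only once ring A exists.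
4. The trione comes from a quaternary keto ester: the acetyl CH3 becomes C-7 (Claisen acylation with a ketal-protected glycolate); the ester carbon becomes C-4a (aldehyde, vinylsilane addition, oxidation).
5. The keto ester comes from ethyl 2-methylacetoacetate and prenyl bromide; C-5 is set by alkylation of a valine-derived chiral enamine.

Key step: step 8

Assumption: in toluene/HMPA the lithium aza-enolate of the D-valine tert-butyl ester enamine is taken to be alkylated on the face that gives the (R)-keto ester; if the sense were the opposite, the L-valine ester would be used with no other change.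

## Route

Step 1
Reactants: 1 ethyl 2-methyl-3-oxobutanoate; 2 D-valine tert-butyl ester
Product: 3 ethyl (Z)-3-{[(2R)-1-tert-butoxy-3-methyl-1-oxobutan-2-yl]amino}-2-methylbut-2-enoate
Conditions: AcOH (cat.), 4 Å molecular sieves, toluene, 60 °C
Reagents that add atoms: D-valine tert-butyl ester 2, CC(C)[C@@H](N)C(=O)OC(C)(C)C
Why: Condensation of the ketone of the β-keto ester with the primary amine (enamine formation, giving a hydrogen-bonded vinylogous carbamate) is favoured over ester aminolysis and installs the chiral auxiliary without touching the valine stereocentre.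

Step 2
Reactants: 3 the enamino ester; 4 prenyl bromide (1-bromo-3-methylbut-2-ene)
Product: 6 ethyl (2R)-2-acetyl-2,5-dimethylhex-4-enoate, via alkylated ketimine 5 (not isolated)
Conditions: LiN(i-Pr)2, toluene, HMPA, −78 °C; 4, −78 to −40 °C; then 1 M aq. HCl, rt
Reagents that add atoms: prenyl bromide 4, CC(C)=CCBr; water, O
Why: Chiral-enamine alkylation: the lithium aza-enolate is held rigid by chelation to the tert-butyl ester, the isopropyl group differentiates the two faces of the HMPA-solvated chelate, prenyl bromide should C-alkylate from the Re face of the aza-enolate α-carbon and set the quaternary centre as (R), and mild acid hydrolysis of ketimine 5 frees the ketone and the auxiliary.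

Step 3
Reactants: 7 methyl glycolate (methyl 2-hydroxyacetate); 8 2-methoxypropene
Product: 9 methyl 2-[(2-methoxypropan-2-yl)oxy]acetate
Conditions: PPTS (1 mol %), CH2Cl2, 0 °C; Et3N quench
Reagents that add atoms: 2-methoxypropene 8, COC(C)=C
Why: Acid-catalysed addition of the alcohol to the enol ether (mixed-ketal formation) is fast at 0 °C and leaves the ester untouched.

Step 4
Reactants: 6 the (R)-keto ester; 9 the ketal-protected glycolate
Product: 10 ethyl (2R)-6-[(2-methoxypropan-2-yl)oxy]-2-methyl-2-(3-methylbut-2-en-1-yl)-3,5-dioxohexanoate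
Conditions: LiN(SiMe3)2 (2.2 equiv), THF, −78 °C; 9, −78 to −20 °C; pH 7 phosphate buffer
Reagents that add atoms: ester 9, COC(=O)COC(C)(C)OC
Why: Crossed Claisen condensation: the acetyl methyl group is the only enolisable position of 6, its lithium enolate is acylated by the activated α-alkoxy ester, deprotonation of the 1,3-dione product drives the reaction, and the ketal and the quaternary centre are inert to base.

Step 5
Reactants: 10 the diketo ester
Product: 11 (2S)-6-[(2-methoxypropan-2-yl)oxy]-2-methyl-2-(3-methylbut-2-en-1-yl)-3,5-dioxohexanal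
Conditions: NaH (1.05 equiv), THF, 0 °C; i-Bu2AlH (1.3 equiv), −78 °C; aq. KNaC4H4O6 (potassium sodium tartrate); used crude
Reagents that add atoms: none
Why: Partial ester reduction with i-Bu2AlH: the dione is first masked as its sodium enolate, which hydride does not attack, and the tetrahedral aluminium hemiacetal of the hindered ester should survive at −78 °C, so the aldehyde is released only on work-up.

Step 6
Reactants: 11 the aldehyde; 12 (E)-(2-bromovinyl)trimethylsilane
Product: 14 (1E,4S)-3-hydroxy-8-[(2-methoxypropan-2-yl)oxy]-4-methyl-4-(3-methylbut-2-en-1-yl)-1-(trimethylsilyl)oct-1-ene-5,7-dione (both C-3 epimers), via vinyllithium 13 (not isolated)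
Conditions: 12 (2.5 equiv), t-BuLi (5.0 equiv), Et2O, −78 °C; then 11, THF, −78 °C; pH 7 phosphate buffer
Reagents that add atoms: (E)-(2-bromovinyl)trimethylsilane 12, Br/C=C/[Si](C)(C)C
Why: Bromine–lithium exchange with retention of the (E) geometry, then 1,2-addition of the vinyllithium to the aldehyde, the first equivalent holding the dione as its unreactive lithium enolate; the new carbinol centre need not be controlled because step 7 removes it.

Step 7
Reactants: 14 the allylic alcohol
Product: 15 (1E,4R)-8-[(2-methoxypropan-2-yl)oxy]-4-methyl-4-(3-methylbut-2-en-1-yl)-1-(trimethylsilyl)oct-1-ene-3,5,7-trione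
Conditions: MnO2 (excess), CH2Cl2, rt; filtered and used at once
Reagents that add atoms: none
Why: Allylic alcohol oxidation on MnO2 is chemoselective under neutral conditions, so the acid-labile ketal, the prenyl group, the vinylsilane and the dione should survive.

Step 8
Reactants: 15 the acyclic trione
Product: 18 (5S)-8-hydroxy-2,2,5-trimethyl-5-(3-methylbut-2-en-1-yl)-2H-chromen-6(5H)-one, via bis-silyl dienol ether 16 (not isolated), via cyclic trienone 17 (not isolated)
Conditions: Me3SiOTf (4.2 equiv), i-Pr2NEt (3.0 equiv), CH2Cl2, −78 °C to rt; then aq. NaHCO3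
Reagents that add atoms: none
Why: Proposed new method: Me3SiOTf/i-Pr2NEt should turn the 5,7-dione into its 1,3-bis(silyloxy)-1,3-diene and the mixed ketal into the isopropenyl ether (16); the terminal, oxygen-bearing diene carbon then adds to the silyl-activated enone carbonyl (intramolecular vinylogous Mukaiyama aldol), loss of silanol gives trienone 17 plus one equivalent of TfOH, and this acid, meeting no free amine, protonates the isopropenyl ether to the 2-oxonia-hexatriene Me2C=O(+)–C(8a)=C(4a)–CH=CH–SiMe3, which closes at the silicon-bearing carbon and expels Me3Si(+). The closest known reaction types are the formal [3+3] cyclisations of 1,3-bis(silyloxy)-1,3-dienes through their terminal carbon, the Mukaiyama aldol condensation, the Me3SiOTf/amine conversion of ketals into enol ethers, and the vinylsilane-terminated (silyl-Prins) cyclisation of oxocarbenium ions to dihydropyrans; new is their linkage through one oxygen that is first the α-substituent of the nucleophile and then the carrier of the electrophile. Ring A closes 6-(enolendo)-exo-trig at the ketone carbon and ring B by a 6π (formally 6-endo-trig) closure of the oxonia-triene with silicon as electrofuge. No new stereocentre is formed, and the quaternary C-5, which has no α-hydrogen, is not at risk. The step needs carbonyl addition by the terminal diene carbon and closure of ring B only after ring A: ring size secures the first (conjugate addition by the terminal carbon would need an eight-membered ring, carbonyl addition by the central carbon a four-membered one, and the silyl group shields the enone terminus from the central carbon), and the second follows because the acid is released only by the elimination and because, once ring A exists, the central carbon could reach the oxocarbenium carbon only through a bridged ring.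

Step 9
Reactants: 18 the chromene-dione; 19 3-phenylpropanoyl chloride
Product: 21 (5S)-8-hydroxy-2,2,5-trimethyl-5-(3-methylbut-2-en-1-yl)-7-(3-phenylpropanoyl)-2H-chromen-6(5H)-one, via enol ester 20 (not isolated)
Conditions: 19, Et3N, CH2Cl2, 0 °C; then DMAP (0.2 equiv), MeCN, 40 °C
Reagents that add atoms: 3-phenylpropanoyl chloride 19, O=C(Cl)CCc1ccccc1
Why: O-acylation of the cyclic 1,3-dione to enol ester 20 and DMAP-catalysed 1,3-acyl shift (O to C) should give the hydrogen-bonded 2-acyl-1,3-dione, C-7 being the only carbon between the two carbonyl groups, while the chromene, the prenyl group and the quaternary centre are inert.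

## Compound list

1 | ethyl 2-methyl-3-oxobutanoate | CCOC(=O)C(C)C(C)=O | starting material
2 | D-valine tert-butyl ester | CC(C)[C@@H](N)C(=O)OC(C)(C)C | starting material
3 | ethyl (Z)-3-{[(2R)-1-tert-butoxy-3-methyl-1-oxobutan-2-yl]amino}-2-methylbut-2-enoate | O=C(OCC)/C(C)=C(\N[C@H](C(C)C)C(=O)OC(C)(C)C)C | intermediate
4 | prenyl bromide | CC(C)=CCBr | starting material
5 | ethyl (2R)-2-{1-[((2R)-1-tert-butoxy-3-methyl-1-oxobutan-2-yl)imino]ethyl}-2,5-dimethylhex-4-enoate | CC(C)=CC[C@](C(=O)OCC)(C)C(C)=N[C@H](C(C)C)C(=O)OC(C)(C)C | intermediate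
6 | ethyl (2R)-2-acetyl-2,5-dimethylhex-4-enoate | CC(C)=CC[C@](C(=O)OCC)(C)C(C)=O | intermediate
7 | methyl glycolate | COC(=O)CO | starting material
8 | 2-methoxypropene | COC(C)=C | starting material
9 | methyl 2-[(2-methoxypropan-2-yl)oxy]acetate | COC(=O)COC(C)(C)OC | intermediate
10 | ethyl (2R)-6-[(2-methoxypropan-2-yl)oxy]-2-methyl-2-(3-methylbut-2-en-1-yl)-3,5-dioxohexanoate | CC(C)=CC[C@](C(=O)OCC)(C)C(=O)CC(=O)COC(C)(C)OC | intermediate
11 | (2S)-6-[(2-methoxypropan-2-yl)oxy]-2-methyl-2-(3-methylbut-2-en-1-yl)-3,5-dioxohexanal | CC(C)=CC[C@](C=O)(C)C(=O)CC(=O)COC(C)(C)OC | intermediate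
12 | (E)-(2-bromovinyl)trimethylsilane | Br/C=C/[Si](C)(C)C | starting material
13 | (E)-2-(trimethylsilyl)vinyllithium | [Li]/C=C/[Si](C)(C)C | intermediate
14 | (1E,4S)-3-hydroxy-8-[(2-methoxypropan-2-yl)oxy]-4-methyl-4-(3-methylbut-2-en-1-yl)-1-(trimethylsilyl)oct-1-ene-5,7-dione | CC(C)=CC[C@](C(O)/C=C/[Si](C)(C)C)(C)C(=O)CC(=O)COC(C)(C)OC | intermediate
15 | (1E,4R)-8-[(2-methoxypropan-2-yl)oxy]-4-methyl-4-(3-methylbut-2-en-1-yl)-1-(trimethylsilyl)oct-1-ene-3,5,7-trione | CC(C)=CC[C@](C(=O)/C=C/[Si](C)(C)C)(C)C(=O)CC(=O)COC(C)(C)OC | intermediate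
16 | (1E,4R)-4-methyl-4-(3-methylbut-2-en-1-yl)-8-(prop-1-en-2-yloxy)-1-(trimethylsilyl)-5,7-bis(trimethylsilyloxy)octa-1,5,7-trien-3-one | CC(C)=CC[C@](C(=O)/C=C/[Si](C)(C)C)(C)C(O[Si](C)(C)C)=CC(O[Si](C)(C)C)=COC(C)=C | intermediate
17 | (4S)-4-methyl-4-(3-methylbut-2-en-1-yl)-2-(prop-1-en-2-yloxy)-5-(trimethylsilyloxy)-3-[(E)-2-(trimethylsilyl)ethenyl]cyclohexa-2,5-dien-1-one | CC(C)=CC[C@]1(C)C(O[Si](C)(C)C)=CC(=O)C(OC(C)=C)=C1/C=C/[Si](C)(C)C | intermediate
18 | (5S)-8-hydroxy-2,2,5-trimethyl-5-(3-methylbut-2-en-1-yl)-2H-chromen-6(5H)-one | CC(C)=CC[C@]1(C)C(=O)C=C(O)C2=C1C=CC(C)(C)O2 | intermediate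
19 | 3-phenylpropanoyl chloride | O=C(Cl)CCc1ccccc1 | starting material
20 | (5S)-2,2,5-trimethyl-5-(3-methylbut-2-en-1-yl)-6-oxo-5,6-dihydro-2H-chromen-8-yl 3-phenylpropanoate | CC(C)=CC[C@]1(C)C(=O)C=C(OC(=O)CCc3ccccc3)C2=C1C=CC(C)(C)O2 | intermediate
21 | (5S)-8-hydroxy-2,2,5-trimethyl-5-(3-methylbut-2-en-1-yl)-7-(3-phenylpropanoyl)-2H-chromen-6(5H)-one | CC(C)=CC[C@]1(C)C(=O)C(C(=O)CCc2ccccc2)=C(O)C2=C1C=CC(C)(C)O2 | target

## Step count and risks

Total steps: 9. Longest linear sequence: 8 steps (1, 2, 4, 5, 6, 7, 8, 9).

**Step 8 (proposed new method).** What may go wrong: conjugate (Mukaiyama–Michael) closure through the central diene carbon instead of carbonyl addition; ionisation of the ketal before ring A is closed, with capture of the oxocarbenium by the central enol carbon; stalling at the aldol adduct; acid-induced cyclisation of the prenyl group onto an enol oxygen. The fallback sets out from 15 and comes back at 18, using known reactions one at a time. LiN(SiMe3)2 (2.2 equiv, THF, −78 °C) forms the dione dianion, whose terminal carbon adds to the enone carbonyl to give (6S)-5-hydroxy-4-[(2-methoxypropan-2-yl)oxy]-6-methyl-6-(3-methylbut-2-en-1-yl)-5-[(E)-2-(trimethylsilyl)ethenyl]cyclohexane-1,3-dione F1. Dehydration under neutral conditions with methyl N-(triethylammoniosulfonyl)carbamate gives (6S)-4-[(2-methoxypropan-2-yl)oxy]-6-methyl-6-(3-methylbut-2-en-1-yl)-5-[(E)-2-(trimethylsilyl)ethenyl]cyclohex-4-ene-1,3-dione F2, with the ketal intact because no acid has been present. F2 is then treated with catalytic Me3SiOTf in CH2Cl2 at −40 °C (vinylsilane-terminated oxocarbenium cyclisation) to give 18.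

**Step 5.** What may go wrong: over-reduction of the ester to the alcohol, lactonisation of the dione enolate onto the ester before reduction, aluminium-induced loss of the ketal, or aldol closure of the dione onto the new aldehyde. The fallback sets out from 6 and comes back at 14; it reduces the ester before the dione is built. LiAlH4 (THF, 0 °C) gives (2S)-2-methyl-2-(3-methylbut-2-en-1-yl)butane-1,3-diol F3. Swern oxidation gives (2S)-2-methyl-2-(3-methylbut-2-en-1-yl)-3-oxobutanal F4. One equivalent of 13 at −78 °C adds to the aldehyde only, to give (1E,4S)-3-hydroxy-4-methyl-4-(3-methylbut-2-en-1-yl)-1-(trimethylsilyl)hex-1-en-5-one F5. Et3SiCl/imidazole gives (1E,4S)-4-methyl-4-(3-methylbut-2-en-1-yl)-3-(triethylsilyloxy)-1-(trimethylsilyl)hex-1-en-5-one F6. Claisen condensation with 9 (LiN(SiMe3)2, THF, −78 °C) gives (1E,4S)-8-[(2-methoxypropan-2-yl)oxy]-4-methyl-4-(3-methylbut-2-en-1-yl)-3-(triethylsilyloxy)-1-(trimethylsilyl)oct-1-ene-5,7-dione F7. Bu4NF (THF, 0 °C) then frees 14.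

**Step 2.** What may go wrong: poor facial selectivity with the allylic bromide, N- instead of C-alkylation, or the opposite sense of induction. The fallback sets out from 1 and comes back at 6. K2CO3 and prenyl bromide 4 in acetone give racemic ethyl 2-acetyl-2,5-dimethylhex-4-enoate F8, which is resolved by preparative chromatography on a chiral stationary phase, the (R) enantiomer being taken on as 6.

Further compounds
F1 | step 8 | (6S)-5-hydroxy-4-[(2-methoxypropan-2-yl)oxy]-6-methyl-6-(3-methylbut-2-en-1-yl)-5-[(E)-2-(trimethylsilyl)ethenyl]cyclohexane-1,3-dione | CC(C)=CC[C@]1(C)C(=O)CC(=O)C(OC(C)(C)OC)C1(O)/C=C/[Si](C)(C)C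
F2 | step 8 | (6S)-4-[(2-methoxypropan-2-yl)oxy]-6-methyl-6-(3-methylbut-2-en-1-yl)-5-[(E)-2-(trimethylsilyl)ethenyl]cyclohex-4-ene-1,3-dione | CC(C)=CC[C@]1(C)C(=O)CC(=O)C(OC(C)(C)OC)=C1/C=C/[Si](C)(C)C
F3 | step 5 | (2S)-2-methyl-2-(3-methylbut-2-en-1-yl)butane-1,3-diol | CC(C)=CC[C@](CO)(C)C(C)O
F4 | step 5 | (2S)-2-methyl-2-(3-methylbut-2-en-1-yl)-3-oxobutanal | CC(C)=CC[C@](C=O)(C)C(C)=O
F5 | step 5 | (1E,4S)-3-hydroxy-4-methyl-4-(3-methylbut-2-en-1-yl)-1-(trimethylsilyl)hex-1-en-5-one | CC(C)=CC[C@](C(O)/C=C/[Si](C)(C)C)(C)C(C)=O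
F6 | step 5 | (1E,4S)-4-methyl-4-(3-methylbut-2-en-1-yl)-3-(triethylsilyloxy)-1-(trimethylsilyl)hex-1-en-5-one | CC(C)=CC[C@](C(O[Si](CC)(CC)CC)/C=C/[Si](C)(C)C)(C)C(C)=O
F7 | step 5 | (1E,4S)-8-[(2-methoxypropan-2-yl)oxy]-4-methyl-4-(3-methylbut-2-en-1-yl)-3-(triethylsilyloxy)-1-(trimethylsilyl)oct-1-ene-5,7-dione | CC(C)=CC[C@](C(O[Si](CC)(CC)CC)/C=C/[Si](C)(C)C)(C)C(=O)CC(=O)COC(C)(C)OC
F8 | step 2 | racemic ethyl 2-acetyl-2,5-dimethylhex-4-enoate | CCOC(=O)C(C)(CC=C(C)C)C(C)=O
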